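**Retrosynthetic overview**

1. Target 25 ⇐ tetraol 24 (triacetylation that spares the hindered C4–OH) ⇐ lactol 21 (syn-alkoxyallylboration, then cross-metathesis) ⇐ cis-fused γ-lactone 20, a temporary ring that ties the C4 oxygen to the first two side-chain carbons.
2. 20 ⇐ bicyclic ketone 11 + (R)-lactate triflate 13 (enolate SN2), then hydroxyl-directed ketone reduction, C7–C8 epoxidation/Ti(III) opening (C7–OH, C8=CH2) and syn-elimination of the tertiary C3–OH (C2=C3).
3. 11 ⇐ acyclic epoxy enol silane 10 by one intramolecular (4+3) cycloaddition that makes C5–C6 and C3a–C8a together: cyclopentane (tether closure) and cycloheptenone (cycloaddition) form in the same step; the γ-lactone follows in step 13 and is reopened in step 18.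
4. Enabling feature: in the seven-membered ring the carbinol C4 lies between C5 and the ring-fusion carbon C3a (C5–C4–C3a = oxyallyl cation retron); C6 and C8a are the 1,4-ends of the C7(OAc)–C8(=CH2) unit (= 3-methyl-1,3-diene retron); the cyclopentene carbons C1–C3 are a three-carbon tether whose methyl-bearing C3 can carry the epoxide oxygen that launches the cation and later leaves as water.
5. 10 ⇐ neryl acetate 1 (SeO2/Wittig for the diene, Sharpless epoxidation for the absolute configuration, MeMgBr for C5).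

Key step: step 9

Remark: the SMILES is read as a trans-fused hydroazulene. Locants are azulene locants (C3a/C8a ring fusion, C4 carbinol, C5 side-chain carbon, C7 acetoxy carbon, C8 methylidene carbon); lactones are numbered as azuleno[4,5-b]furans; primed locants (C2′–C5′) refer to the heptenyl side chain.

**Route**

Step 1
Reactants: 1 neryl acetate
Product: 3 (2Z,6E)-3,7-dimethyl-8-oxoocta-2,6-dien-1-yl acetate, via allylic alcohol 2 (not isolated)
Conditions: SeO2 (cat.), t-BuOOH, salicylic acid (cat.), CH2Cl2, rt; crude product, then MnO2, CH2Cl2, rt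
Reagents that add atoms: tert-butyl hydroperoxide, CC(C)(C)OO
Why: Selenium dioxide allylic oxidation (ene/[2,3] sequence) should attack the (E)-methyl group of the electron-rich terminal alkene, and MnO2 should converge alcohol 2 and any aldehyde already formed to the (E)-enal.

Step 2
Reactants: 3 (2Z,6E)-3,7-dimethyl-8-oxoocta-2,6-dien-1-yl acetate
Product: 4 (2Z,6E)-3,7-dimethylnona-2,6,8-trien-1-yl acetate
Conditions: Ph3PCH3Br, KHMDS, THF, −78 to 0 °C
Reagents that add atoms: methyltriphenylphosphonium bromide, C[P+](c1ccccc1)(c1ccccc1)c1ccccc1.[Br-]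
Why: Wittig methylenation of the enal should give the (E)-3-methyl-1,3-diene without touching either trisubstituted alkene, the aldehyde reacting much faster than the acetate at low temperature.

Step 3
Reactants: 4 (2Z,6E)-3,7-dimethylnona-2,6,8-trien-1-yl acetate
Product: 5 (2Z,6E)-3,7-dimethylnona-2,6,8-trien-1-ol
Conditions: K2CO3 (0.2 equiv), MeOH, rt
Reagents that add atoms: none
Why: Base-catalysed transesterification (methanolysis) should free the allylic alcohol needed to direct the epoxidation.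

Step 4
Reactants: 5 (2Z,6E)-3,7-dimethylnona-2,6,8-trien-1-ol
Product: 6 [(2S,3R)-3-methyl-3-[(3E)-4-methylhexa-3,5-dien-1-yl]oxiran-2-yl]methanol
Conditions: Ti(OiPr)4 (cat.), L-(+)-diethyl tartrate (cat.), t-BuOOH, 4 Å MS, CH2Cl2, −20 °C
Reagents that add atoms: tert-butyl hydroperoxide, CC(C)(C)OO
Why: Sharpless asymmetric epoxidation should epoxidise only the allylic-alcohol alkene, and L-(+)-tartrate should deliver oxygen to the face that gives the (2S,3R)-oxirane, as for nerol; this sets the absolute configuration of the whole route.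

Step 5
Reactants: 6 [(2S,3R)-3-methyl-3-[(3E)-4-methylhexa-3,5-dien-1-yl]oxiran-2-yl]methanol
Product: 7 (2R,3R)-3-methyl-3-[(3E)-4-methylhexa-3,5-dien-1-yl]oxirane-2-carbaldehyde
Conditions: Dess–Martin periodinane, NaHCO3, CH2Cl2, 0 °C
Reagents that add atoms: none
Why: Buffered Dess–Martin oxidation should give the epoxy aldehyde without opening the oxirane or epimerising C2.

Step 6
Reactants: 7 (2R,3R)-3-methyl-3-[(3E)-4-methylhexa-3,5-dien-1-yl]oxirane-2-carbaldehyde
Product: 8 1-[(2S,3R)-3-methyl-3-[(3E)-4-methylhexa-3,5-dien-1-yl]oxiran-2-yl]ethan-1-ol (both carbinol epimers)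
Conditions: MeMgBr, THF, −78 °C
Reagents that add atoms: methylmagnesium bromide, C[Mg]Br
Why: Grignard addition to the aldehyde brings in the carbon that becomes C5; the new carbinol centre need not be controlled because it is oxidised in the next step.

Step 7
Reactants: 8 1-[(2S,3R)-3-methyl-3-[(3E)-4-methylhexa-3,5-dien-1-yl]oxiran-2-yl]ethan-1-ol
Product: 9 1-[(2R,3R)-3-methyl-3-[(3E)-4-methylhexa-3,5-dien-1-yl]oxiran-2-yl]ethan-1-one
Conditions: Dess–Martin periodinane, NaHCO3, CH2Cl2, 0 °C to rt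
Reagents that add atoms: none
Why: Dess–Martin oxidation should converge both epimers to the α,β-epoxy methyl ketone.

Step 8
Reactants: 9 1-[(2R,3R)-3-methyl-3-[(3E)-4-methylhexa-3,5-dien-1-yl]oxiran-2-yl]ethan-1-one
Product: 10 triethyl({1-[(2R,3R)-3-methyl-3-[(3E)-4-methylhexa-3,5-dien-1-yl]oxiran-2-yl]ethenyl}oxy)silane
Conditions: TESOTf, Et3N, CH2Cl2, −78 to 0 °C
Reagents that add atoms: triethylsilyl trifluoromethanesulfonate, CC[Si](CC)(CC)OS(=O)(=O)C(F)(F)F
Why: Soft enolisation/O-silylation (silyl triflate–amine) can only take place toward the methyl group, so the 2-silyloxyallyl unit should form regiospecifically, the excess amine keeping the oxirane unactivated.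

Step 9
Reactants: 10 triethyl({1-[(2R,3R)-3-methyl-3-[(3E)-4-methylhexa-3,5-dien-1-yl]oxiran-2-yl]ethenyl}oxy)silane
Product: 11 (3R,3aS,8aR)-3,8-dimethyl-3-[(triethylsilyl)oxy]-2,3,3a,5,6,8a-hexahydroazulen-4(1H)-one
Conditions: TESOTf (10–20 mol%), CH2Cl2 (0.01 M), −78 to −40 °C
Reagents that add atoms: none
Why: Et3Si+ from the catalyst silylates the oxirane oxygen, the C–O bond at the oxirane carbon next to the enol silane ionises with 2-(silyloxy)allyl cation character while the tethered (E)-3-methyl-1,3-diene bonds to both ends of that three-carbon unit (C5–C6 and C3a–C8a), and the silyl group on the resulting oxocarbenium oxygen is passed to the next oxirane, leaving the ketone and the tertiary silyl ether. The closest known reaction type is the silyl-triflate-catalysed intramolecular (4+3) cycloaddition of epoxy enol silanes with a tethered diene, a variant of the intramolecular oxyallyl-cation (4+3) cycloaddition with a three-atom tether. The five-membered ring closes by 5-exo attack of the diene terminus on the opening oxirane carbon (the breaking C–O bond lies outside the new ring), and the seven-membered ring closes as the 4C+3C ring of the cycloaddition. C3a should be set by backside (inverting) opening of the (2R)-oxirane carbon, C8a by the E geometry of the diene in an extended transition state that places H-3a and H-8a trans, and C3 is carried over unchanged from the Sharpless epoxide. The step needs opening at the secondary, enol-silane-activated carbon and not at the tertiary one, the extended and not the compact transition state, and ring closure faster than proton loss; the allylic activation, the three-carbon tether (only the activated carbon can be reached through a five-membered transition state) and the (E)-diene are the substrate features relied on.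

Step 10
Reactants: 12 methyl (R)-lactate
Product: 13 methyl (2R)-2-{[(trifluoromethyl)sulfonyl]oxy}propanoate
Conditions: Tf2O, 2,6-lutidine, CH2Cl2, −78 °C
Reagents that add atoms: trifluoromethanesulfonic anhydride, O=S(=O)(OS(=O)(=O)C(F)(F)F)C(F)(F)F
Why: O-Sulfonylation does not touch the stereocentre, so the (R)-triflate should be obtained with full retention.

Step 11
Reactants: 11 (3R,3aS,8aR)-3,8-dimethyl-3-[(triethylsilyl)oxy]-2,3,3a,5,6,8a-hexahydroazulen-4(1H)-one, 13 methyl (2R)-2-{[(trifluoromethyl)sulfonyl]oxy}propanoate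
Product: 14 methyl (2R)-2-[(3R,3aS,5S,8aR)-3,8-dimethyl-4-oxo-3-[(triethylsilyl)oxy]-1,2,3,3a,4,5,6,8a-octahydroazulen-5-yl]propanoate
Conditions: LDA, THF, −78 °C; then 13, −78 to −40 °C
Reagents that add atoms: none
Why: Kinetic deprotonation should occur at the C5 methylene (the C3a methine is shielded by the quaternary C3), and enolate SN2 alkylation by the α-triflyloxy ester with inversion sets C2′ (R), while attack on the exo face of the chair-like cycloheptenolate (the face of the axial H-3a) should set C5 (S).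

Step 12
Reactants: 14 methyl (2R)-2-[(3R,3aS,5S,8aR)-3,8-dimethyl-4-oxo-3-[(triethylsilyl)oxy]-1,2,3,3a,4,5,6,8a-octahydroazulen-5-yl]propanoate
Product: 15 methyl (2R)-2-[(3R,3aS,5S,8aR)-3-hydroxy-3,8-dimethyl-4-oxo-1,2,3,3a,4,5,6,8a-octahydroazulen-5-yl]propanoate
Conditions: HF·pyridine, pyridine, THF, 0 °C
Reagents that add atoms: none
Why: Fluoride desilylation under buffered, non-basic conditions should free the tertiary alcohol without retro-aldol cleavage of the β-hydroxy ketone or epimerisation at C5.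

Step 13
Reactants: 15 methyl (2R)-2-[(3R,3aS,5S,8aR)-3-hydroxy-3,8-dimethyl-4-oxo-1,2,3,3a,4,5,6,8a-octahydroazulen-5-yl]propanoate
Product: 17 (3R,3aS,6aR,9R,9aR,9bR)-9-hydroxy-3,6,9-trimethyl-3a,4,6a,7,8,9,9a,9b-octahydroazuleno[4,5-b]furan-2(3H)-one, via diol ester 16 (not isolated)
Conditions: Me4NBH(OAc)3, MeCN/AcOH, −30 to 0 °C; then CSA (cat.), CH2Cl2, rt
Reagents that add atoms: none
Why: In this hydroxyl-directed triacetoxyborohydride reduction (Evans–Saksena type) the tertiary C3–OH, which lies on the same side of the cyclopentane as C4, should bind boron and deliver hydride through a six-membered chair to give the C4 alcohol anti to the C3a–C8a bond (4R, cis to H-3a and to the C5 substituent), after which the cis γ-hydroxy ester lactonises under acid catalysis.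

Step 14
Reactants: 17 (3R,3aS,6aR,9R,9aR,9bR)-9-hydroxy-3,6,9-trimethyl-3a,4,6a,7,8,9,9a,9b-octahydroazuleno[4,5-b]furan-2(3H)-one
Product: 18 (3R,3aS,5R,6S,6aR,9R,9aR,9bR)-5,6-epoxy-9-hydroxy-3,6,9-trimethyldecahydroazuleno[4,5-b]furan-2(3H)-one
Conditions: m-CPBA, CH2Cl2, 0 °C
Reagents that add atoms: 3-chloroperoxybenzoic acid, OOC(=O)c1cccc(Cl)c1
Why: Prilezhaev epoxidation of the only alkene; in the chair-like cycloheptene the pseudo-axial lactone carbon on C3a covers one face, so the peracid should add to the opposite face (cis to H-6a), which fixes the configuration of the later ring acetoxy carbon.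

Step 15
Reactants: 18 (3R,3aS,5R,6S,6aR,9R,9aR,9bR)-5,6-epoxy-9-hydroxy-3,6,9-trimethyldecahydroazuleno[4,5-b]furan-2(3H)-one
Product: 19 (3R,3aS,5R,6S,6aR,9aS,9bR)-5,6-epoxy-3,6,9-trimethyl-3a,4,5,6,6a,7,9a,9b-octahydroazuleno[4,5-b]furan-2(3H)-one
Conditions: Burgess reagent, toluene, 50 °C
Reagents that add atoms: none
Why: Burgess dehydration is a thermal syn-elimination of the sulfamate ester; H-9a is anti to the leaving group and cannot take part, so elimination should go toward C8 and give the more substituted endocyclic alkene, with oxirane and lactone inert.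

Step 16
Reactants: 19 (3R,3aS,5R,6S,6aR,9aS,9bR)-5,6-epoxy-3,6,9-trimethyl-3a,4,5,6,6a,7,9a,9b-octahydroazuleno[4,5-b]furan-2(3H)-one
Product: 20 (3R,3aS,5R,6aR,9aS,9bR)-5-hydroxy-3,9-dimethyl-6-methylidene-3a,4,5,6,6a,7,9a,9b-octahydroazuleno[4,5-b]furan-2(3H)-one
Conditions: Cp2TiCl2 (2.5 equiv), Mn dust, THF, rt; aq. HCl work-up
Reagents that add atoms: none
Why: Titanocene(III)-mediated homolytic epoxide opening (Nugent–RajanBabu type) gives the tertiary C6 radical, which is trapped by a second Ti(III) and should lose a β-hydrogen from the methyl group, the usual preference, to give the exocyclic methylene with the C5–O configuration of the oxirane retained.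

Step 17
Reactants: 20 (3R,3aS,5R,6aR,9aS,9bR)-5-hydroxy-3,9-dimethyl-6-methylidene-3a,4,5,6,6a,7,9a,9b-octahydroazuleno[4,5-b]furan-2(3H)-one
Product: 21 (3R,3aS,5R,6aR,9aS,9bR)-3,9-dimethyl-6-methylidene-2,3,3a,4,5,6,6a,7,9a,9b-decahydroazuleno[4,5-b]furan-2,5-diol (lactol, both anomers)
Conditions: DIBAL-H (2.2 equiv), CH2Cl2, −78 °C
Reagents that add atoms: none
Why: Partial reduction of a γ-lactone by DIBAL-H at low temperature should stop at the lactol, the free hydroxyl only consuming one extra equivalent of hydride.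

Step 18
Reactants: 21 (3R,3aS,5R,6aR,9aS,9bR)-3,9-dimethyl-6-methylidene-2,3,3a,4,5,6,6a,7,9a,9b-decahydroazuleno[4,5-b]furan-2,5-diol
Product: 22 (2R,3S,4S)-2-[(3aS,4R,5S,7R,8aR)-4,7-dihydroxy-3-methyl-8-methylidene-1,3a,4,5,6,7,8,8a-octahydroazulen-5-yl]-4-(methoxymethoxy)hex-5-en-3-ol
Conditions: allyl methoxymethyl ether, s-BuLi, THF, −78 °C; (+)-Ipc2BOMe; BF3·OEt2; then 21 (reagent in excess), −78 °C to rt; ethanolamine work-up
Reagents that add atoms: allyl methoxymethyl ether, C=CCOCOC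
Why: Brown (Z)-γ-alkoxyallylboration proceeds through a closed chair transition state on the hydroxy aldehyde in equilibrium with the lactol: the Z geometry should give the syn diol monoether, and the (−)-α-pinene-derived isopinocampheyl groups should direct attack to the Re face of the aldehyde, setting C3′ (S) and C4′ (S) under reagent control while the opened template frees the C4 hydroxyl.

Step 19
Reactants: 22 (2R,3S,4S)-2-[(3aS,4R,5S,7R,8aR)-4,7-dihydroxy-3-methyl-8-methylidene-1,3a,4,5,6,7,8,8a-octahydroazulen-5-yl]-4-(methoxymethoxy)hex-5-en-3-ol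
Product: 23 (2R,3S,4S)-2-[(3aS,4R,5S,7R,8aR)-4,7-dihydroxy-3-methyl-8-methylidene-1,3a,4,5,6,7,8,8a-octahydroazulen-5-yl]hex-5-ene-3,4-diol
Conditions: HCl (cat.), MeOH, rt
Reagents that add atoms: none
Why: Acid-catalysed acetal exchange with methanol should remove the methoxymethyl group at the stage where the allylic C4′ oxygen is flanked only by a terminal vinyl group and is therefore not prone to ionisation.

Step 20
Reactants: 23 (2R,3S,4S)-2-[(3aS,4R,5S,7R,8aR)-4,7-dihydroxy-3-methyl-8-methylidene-1,3a,4,5,6,7,8,8a-octahydroazulen-5-yl]hex-5-ene-3,4-diol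
Product: 24 (2R,3S,4S)-2-[(3aS,4R,5S,7R,8aR)-4,7-dihydroxy-3-methyl-8-methylidene-1,3a,4,5,6,7,8,8a-octahydroazulen-5-yl]-6-methylhept-5-ene-3,4-diol
Conditions: Grubbs second-generation catalyst (5 mol%), 2-methyl-2-butene (large excess), CH2Cl2, 40 °C
Reagents that add atoms: 2-methyl-2-butene, CC=C(C)C
Why: Olefin cross-metathesis with 2-methyl-2-butene should convert only the monosubstituted vinyl group into the isobutenyl group, the 1,1-disubstituted and trisubstituted ring alkenes being too hindered to enter the catalytic cycle.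

Step 21
Reactants: 24 (2R,3S,4S)-2-[(3aS,4R,5S,7R,8aR)-4,7-dihydroxy-3-methyl-8-methylidene-1,3a,4,5,6,7,8,8a-octahydroazulen-5-yl]-6-methylhept-5-ene-3,4-diol
Product: 25 (2R,3S,4S)-2-[(3aS,4R,5S,7R,8aR)-7-acetoxy-4-hydroxy-3-methyl-8-methylidene-1,3a,4,5,6,7,8,8a-octahydroazulen-5-yl]-6-methylhept-5-ene-3,4-diyl diacetate
Conditions: Ac2O (3.3 equiv), pyridine, CH2Cl2, 0 °C to rt, no DMAP
Reagents that add atoms: acetic anhydride, CC(=O)OC(C)=O
Why: Sterically controlled acylation: the C4 carbinol sits between the ring-fusion methine and the branched C5 methine and should stay free under DMAP-free conditions, while the allylic C7–OH and the two side-chain hydroxyls are acetylated.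

**Compound list**

1 | neryl acetate, (2Z)-3,7-dimethylocta-2,6-dien-1-yl acetate | CC(C)=CCC/C(C)=C\COC(C)=O | starting material
2 | (2Z,6E)-8-hydroxy-3,7-dimethylocta-2,6-dien-1-yl acetate | OC/C(C)=C/CC/C(C)=C\COC(C)=O | intermediate
3 | (2Z,6E)-3,7-dimethyl-8-oxoocta-2,6-dien-1-yl acetate | O=C/C(C)=C/CC/C(C)=C\COC(C)=O | intermediate
4 | (2Z,6E)-3,7-dimethylnona-2,6,8-trien-1-yl acetate | C=C/C(C)=C/CC/C(C)=C\COC(C)=O | intermediate
5 | (2Z,6E)-3,7-dimethylnona-2,6,8-trien-1-ol | C=C/C(C)=C/CC/C(C)=C\CO | intermediate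
6 | [(2S,3R)-3-methyl-3-[(3E)-4-methylhexa-3,5-dien-1-yl]oxiran-2-yl]methanol | OC[C@@H]1O[C@]1(C)CC/C=C(\C)C=C | intermediate
7 | (2R,3R)-3-methyl-3-[(3E)-4-methylhexa-3,5-dien-1-yl]oxirane-2-carbaldehyde | O=C[C@@H]1O[C@]1(C)CC/C=C(\C)C=C | intermediate
8 | 1-[(2S,3R)-3-methyl-3-[(3E)-4-methylhexa-3,5-dien-1-yl]oxiran-2-yl]ethan-1-ol (both carbinol epimers) | CC(O)[C@@H]1O[C@]1(C)CC/C=C(\C)C=C | intermediate
9 | 1-[(2R,3R)-3-methyl-3-[(3E)-4-methylhexa-3,5-dien-1-yl]oxiran-2-yl]ethan-1-one | CC(=O)[C@@H]1O[C@]1(C)CC/C=C(\C)C=C | intermediate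
10 | triethyl({1-[(2R,3R)-3-methyl-3-[(3E)-4-methylhexa-3,5-dien-1-yl]oxiran-2-yl]ethenyl}oxy)silane | C=C(O[Si](CC)(CC)CC)[C@@H]1O[C@]1(C)CC/C=C(\C)C=C | intermediate
11 | (3R,3aS,8aR)-3,8-dimethyl-3-[(triethylsilyl)oxy]-2,3,3a,5,6,8a-hexahydroazulen-4(1H)-one (trans-fused; silyloxy group cis to C4 on the five-membered ring) | CC1=CCCC(=O)[C@@H]2[C@](C)(O[Si](CC)(CC)CC)CC[C@@H]12 | intermediate
12 | methyl (R)-lactate | C[C@@H](O)C(=O)OC | starting material
13 | methyl (2R)-2-{[(trifluoromethyl)sulfonyl]oxy}propanoate | C[C@@H](OS(=O)(=O)C(F)(F)F)C(=O)OC | intermediate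
14 | methyl (2R)-2-[(3R,3aS,5S,8aR)-3,8-dimethyl-4-oxo-3-[(triethylsilyl)oxy]-1,2,3,3a,4,5,6,8a-octahydroazulen-5-yl]propanoate | CC1=CC[C@@H]([C@@H](C)C(=O)OC)C(=O)[C@@H]2[C@](C)(O[Si](CC)(CC)CC)CC[C@@H]12 | intermediate
15 | methyl (2R)-2-[(3R,3aS,5S,8aR)-3-hydroxy-3,8-dimethyl-4-oxo-1,2,3,3a,4,5,6,8a-octahydroazulen-5-yl]propanoate | CC1=CC[C@@H]([C@@H](C)C(=O)OC)C(=O)[C@@H]2[C@](C)(O)CC[C@@H]12 | intermediate
16 | methyl (2R)-2-[(3R,3aR,4R,5S,8aR)-3,4-dihydroxy-3,8-dimethyl-1,2,3,3a,4,5,6,8a-octahydroazulen-5-yl]propanoate | CC1=CC[C@@H]([C@@H](C)C(=O)OC)[C@@H](O)[C@@H]2[C@](C)(O)CC[C@@H]12 | intermediate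
17 | (3R,3aS,6aR,9R,9aR,9bR)-9-hydroxy-3,6,9-trimethyl-3a,4,6a,7,8,9,9a,9b-octahydroazuleno[4,5-b]furan-2(3H)-one | CC1=CC[C@H]3[C@@H](C)C(=O)O[C@H]3[C@@H]2[C@](C)(O)CC[C@@H]12 | intermediate
18 | (3R,3aS,5R,6S,6aR,9R,9aR,9bR)-5,6-epoxy-9-hydroxy-3,6,9-trimethyldecahydroazuleno[4,5-b]furan-2(3H)-one (oxirane cis to H-6a) | C[C@@]12O[C@@H]1C[C@H]3[C@@H](C)C(=O)O[C@H]3[C@@H]4[C@](C)(O)CC[C@@H]24 | intermediate
19 | (3R,3aS,5R,6S,6aR,9aS,9bR)-5,6-epoxy-3,6,9-trimethyl-3a,4,5,6,6a,7,9a,9b-octahydroazuleno[4,5-b]furan-2(3H)-one | C[C@@]12O[C@@H]1C[C@H]3[C@@H](C)C(=O)O[C@H]3[C@@H]4C(C)=CC[C@@H]24 | intermediate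
20 | (3R,3aS,5R,6aR,9aS,9bR)-5-hydroxy-3,9-dimethyl-6-methylidene-3a,4,5,6,6a,7,9a,9b-octahydroazuleno[4,5-b]furan-2(3H)-one | C=C1[C@H](O)C[C@H]3[C@@H](C)C(=O)O[C@H]3[C@@H]2C(C)=CC[C@@H]12 | intermediate
21 | (3R,3aS,5R,6aR,9aS,9bR)-3,9-dimethyl-6-methylidene-2,3,3a,4,5,6,6a,7,9a,9b-decahydroazuleno[4,5-b]furan-2,5-diol (lactol, both anomers) | C=C1[C@H](O)C[C@H]3[C@@H](C)C(O)O[C@H]3[C@@H]2C(C)=CC[C@@H]12 | intermediate
22 | (2R,3S,4S)-2-[(3aS,4R,5S,7R,8aR)-4,7-dihydroxy-3-methyl-8-methylidene-1,3a,4,5,6,7,8,8a-octahydroazulen-5-yl]-4-(methoxymethoxy)hex-5-en-3-ol | C=C1[C@H](O)C[C@@H]([C@@H](C)[C@H](O)[C@H](C=C)OCOC)[C@@H](O)[C@@H]2C(C)=CC[C@@H]12 | intermediate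
23 | (2R,3S,4S)-2-[(3aS,4R,5S,7R,8aR)-4,7-dihydroxy-3-methyl-8-methylidene-1,3a,4,5,6,7,8,8a-octahydroazulen-5-yl]hex-5-ene-3,4-diol | C=C1[C@H](O)C[C@@H]([C@@H](C)[C@H](O)[C@H](C=C)O)[C@@H](O)[C@@H]2C(C)=CC[C@@H]12 | intermediate
24 | (2R,3S,4S)-2-[(3aS,4R,5S,7R,8aR)-4,7-dihydroxy-3-methyl-8-methylidene-1,3a,4,5,6,7,8,8a-octahydroazulen-5-yl]-6-methylhept-5-ene-3,4-diol | C=C1[C@H](O)C[C@@H]([C@@H](C)[C@H](O)[C@H](C=C(C)C)O)[C@@H](O)[C@@H]2C(C)=CC[C@@H]12 | intermediate
25 | (2R,3S,4S)-2-[(3aS,4R,5S,7R,8aR)-7-acetoxy-4-hydroxy-3-methyl-8-methylidene-1,3a,4,5,6,7,8,8a-octahydroazulen-5-yl]-6-methylhept-5-ene-3,4-diyl diacetate | C=C1[C@H](OC(C)=O)C[C@@H]([C@@H](C)[C@H](OC(C)=O)[C@H](C=C(C)C)OC(C)=O)[C@@H](O)[C@@H]2C(C)=CC[C@@H]12 | target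

**Totals and risks**

Total step count: 21. Longest linear sequence: 20 steps (1 to 25 through steps 1–9 and 11–21); step 10 is a one-step branch.

Steps most likely to fail:

1. Step 9. The silyl-activated oxirane may ionise at its tertiary carbon (hydride shift or proton loss instead of cycloaddition), or the cycloaddition may pass through the compact transition state and give the cis-fused isomer. The fallback sets out from 9 and comes back at 11, generating the same oxyallyl cation from an α-chloro ketone under basic ionising conditions. Samarium diiodide (THF/MeOH, −90 °C) should cleave the Cα–O bond of the epoxy ketone reductively to give (4R,7E)-4-hydroxy-4,8-dimethyldeca-7,9-dien-2-one F1 with the tertiary carbinol centre intact. TESOTf/2,6-lutidine gives its silyl ether, (4R,7E)-4,8-dimethyl-4-[(triethylsilyl)oxy]deca-7,9-dien-2-one F2. LDA/TMSCl at −78 °C gives the methyl-side silyl enol ether, (4R,7E)-4,8-dimethyl-4-[(triethylsilyl)oxy]-2-[(trimethylsilyl)oxy]deca-1,7,9-triene F3, and N-chlorosuccinimide converts it into (4R,7E)-1-chloro-4,8-dimethyl-4-[(triethylsilyl)oxy]deca-7,9-dien-2-one F4. Et3N in trifluoroethanol (Föhlisch conditions) should then enolise F4 toward C3, ionise chloride and close the intramolecular (4+3) cycloadduct 11. Here facial control rests only on the silyloxy-bearing stereocentre, so separation of diastereomers is to be expected.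

2. Step 11. C-alkylation by the secondary triflate may lose to O-alkylation, to elimination of triflic acid from 13, or to proton exchange that equilibrates C5. The fallback sets out from 11 and comes back at 17, using a primary electrophile and setting C3 of the lactone on the lactone template. LDA then methyl bromoacetate gives methyl 2-[(3R,3aS,5S,8aR)-3,8-dimethyl-4-oxo-3-[(triethylsilyl)oxy]-1,2,3,3a,4,5,6,8a-octahydroazulen-5-yl]acetate F5. HF·pyridine gives the β-hydroxy ketone, methyl 2-[(3R,3aS,5S,8aR)-3-hydroxy-3,8-dimethyl-4-oxo-1,2,3,3a,4,5,6,8a-octahydroazulen-5-yl]acetate F6. The directed reduction of step 13 gives methyl 2-[(3R,3aR,4R,5S,8aR)-3,4-dihydroxy-3,8-dimethyl-1,2,3,3a,4,5,6,8a-octahydroazulen-5-yl]acetate F7, which lactonises to (3aS,6aR,9R,9aR,9bR)-9-hydroxy-6,9-dimethyl-3a,4,6a,7,8,9,9a,9b-octahydroazuleno[4,5-b]furan-2(3H)-one F8. LDA (2.2 equiv) then MeI should methylate the lactone enolate on its convex face and give the C3 epimer, (3S,3aS,6aR,9R,9aR,9bR)-9-hydroxy-3,6,9-trimethyl-3a,4,6a,7,8,9,9a,9b-octahydroazuleno[4,5-b]furan-2(3H)-one F9. Renewed deprotonation (LDA, −78 °C) and kinetic protonation on the same convex face (2,6-di-tert-butylphenol) should turn the methyl group to the concave face and give 17.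

3. Step 14. Poor facial selectivity of the epoxidation on the flexible seven-membered ring would give the wrong configuration at the ring carbinol of 20.

Further compounds
F1 | step 9 | (4R,7E)-4-hydroxy-4,8-dimethyldeca-7,9-dien-2-one | CC(=O)C[C@](C)(O)CC/C=C(\C)C=C
F2 | step 9 | (4R,7E)-4,8-dimethyl-4-[(triethylsilyl)oxy]deca-7,9-dien-2-one | CC(=O)C[C@](C)(O[Si](CC)(CC)CC)CC/C=C(\C)C=C
F3 | step 9 | (4R,7E)-4,8-dimethyl-4-[(triethylsilyl)oxy]-2-[(trimethylsilyl)oxy]deca-1,7,9-triene | C=C(O[Si](C)(C)C)C[C@](C)(O[Si](CC)(CC)CC)CC/C=C(\C)C=C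
F4 | step 9 | (4R,7E)-1-chloro-4,8-dimethyl-4-[(triethylsilyl)oxy]deca-7,9-dien-2-one | ClCC(=O)C[C@](C)(O[Si](CC)(CC)CC)CC/C=C(\C)C=C
F5 | step 11 | methyl 2-[(3R,3aS,5S,8aR)-3,8-dimethyl-4-oxo-3-[(triethylsilyl)oxy]-1,2,3,3a,4,5,6,8a-octahydroazulen-5-yl]acetate | CC1=CC[C@@H](CC(=O)OC)C(=O)[C@@H]2[C@](C)(O[Si](CC)(CC)CC)CC[C@@H]12
F6 | step 11 | methyl 2-[(3R,3aS,5S,8aR)-3-hydroxy-3,8-dimethyl-4-oxo-1,2,3,3a,4,5,6,8a-octahydroazulen-5-yl]acetate | CC1=CC[C@@H](CC(=O)OC)C(=O)[C@@H]2[C@](C)(O)CC[C@@H]12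
F7 | step 11 | methyl 2-[(3R,3aR,4R,5S,8aR)-3,4-dihydroxy-3,8-dimethyl-1,2,3,3a,4,5,6,8a-octahydroazulen-5-yl]acetate | CC1=CC[C@@H](CC(=O)OC)[C@@H](O)[C@@H]2[C@](C)(O)CC[C@@H]12
F8 | step 11 | (3aS,6aR,9R,9aR,9bR)-9-hydroxy-6,9-dimethyl-3a,4,6a,7,8,9,9a,9b-octahydroazuleno[4,5-b]furan-2(3H)-one | CC1=CC[C@H]3CC(=O)O[C@H]3[C@@H]2[C@](C)(O)CC[C@@H]12
F9 | step 11 | (3S,3aS,6aR,9R,9aR,9bR)-9-hydroxy-3,6,9-trimethyl-3a,4,6a,7,8,9,9a,9b-octahydroazuleno[4,5-b]furan-2(3H)-one | CC1=CC[C@H]3[C@H](C)C(=O)O[C@H]3[C@@H]2[C@](C)(O)CC[C@@H]12
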